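## The problem

The target is a biflavanone in which C3 of a catechol-bearing flavanone (upper unit, rings A, B and C) is bonded to the aromatic carbon C8'' of a 4-hydroxyphenyl flavanone (lower unit), so the inter-unit bond joins a secondary sp3 carbon to an arene carbon flanked by two oxygens. There are three stereocentres: C2 (R) and C3 (S), trans on upper ring C, and C2'' (R) on lower ring C. C2 and C3 are adjacent and can be set in one event, whereas C2'' lies across the lower aromatic ring from C3 and needs its own reagent control. Both heterocycles are 2-arylchroman-4-ones that open under base by retro-oxa-Michael reaction, and the upper C3–H, acidified by the ketone and the aryl group, would let base erase C2 and C3 together. The seven phenols (one catechol, two phloroglucinol-type rings) are sensitive to oxidants and base, which argues for one neutral unmasking at the end. Lower ring C must close onto the oxygen next to the inter-unit bond (8''-link) and not onto the other ortho oxygen (6''-link). The enabling feature lies in the upper unit: O1–C8a–C4a–C4 is the oxadiene of an o-quinone methide of ring A, and C2–C3 with its two aryl groups is an (E)-stilbene whose geometry encodes the trans relation. The para oxygen of the catechol ring polarises that alkene in the sense needed for O1–C2 and C3–C4 to form together.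

## Retrosynthesis

**20 ⇒ 19.** No skeletal bond is cut; the seven phenols of target 20 are returned to benzyl ethers in 19. One protecting group throughout means one neutral hydrogenolysis ends the synthesis, and neither flavanone meets acid or base once it exists. The forward step must spare two aryl ketones and two benzylic C2–O bonds.

**19 ⇒ 18 ⇒ 17.** The upper C4 carbonyl is taken back through alcohol 18 to the methylene of flavan 17. Carrying the ketone from an earlier stage would expose the doubly activated C3–H and the ring-opening pathway to every basic step in between; as a flavan the upper unit has neither liability. The forward reaction is a site-selective benzylic oxidation. C4 is the only methylene ortho and para to two ether oxygens of ring A, which is what makes it selective.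

**17 ⇒ 15 + 16.** The C2''–aryl bond is cut, giving chromone 15 and boronic acid 16. The neighbouring cut, O1''–C2'' (closure of a hydroxychalcone), is reversible, its C2'' epimers are close in energy, and it is hard to control with a catalyst. A conjugate arylation is irreversible and ligand-controlled. The cut removes the last stereocentre and the lower aryl ring. The forward step must arylate a hindered 5-alkoxy-8-aryl chromone on one face without opening the product.

**15 ⇒ 13 (through 14).** O1''–C2'' and C2''–C3'' are cut; C2'' is a one-carbon unit condensed onto the methyl ketone of 13, and enaminone 14 closes onto the free phenol. Whether the chromone is 8''- or 6''-linked depends only on which ortho hydroxyl of 13 is free. The ring-regiochemistry question is thereby moved to a protecting-group pattern.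

**13 ⇒ 12 ⇒ 11.** Only protecting groups change: the two lower-ring benzyl ethers of 13 go back to triol 12, and its three hydroxyls to the pivalates of 11. The esters are needed because the lower ring must be a poor cation-stabilising group in the key step. The acetyl group is carried from the start, so no Friedel–Crafts acylation has to distinguish two electron-rich rings later. The forward steps are ester cleavage on a base-stable flavan and a dibenzylation that leaves the most hindered, chelated hydroxyl free.

**11 ⇒ 3 + 9 (through 10).** O1–C2 and C3–C4 are cut together, a retro oxa-[4+2]. This is the only cut that removes ring C and both adjacent stereocentres at once, and it gives two fragments of similar size: salicyl alcohol 3 (source of o-quinone methide 10) and stilbene 9. Cutting C2–C3 or C3–C8'' instead would leave a ring closure and a stereocentre to be dealt with separately. The forward reaction must be regioselective, trans-selective and enantioselective.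

**9 ⇒ 8 + 5; 8 ⇒ 7 ⇒ 6; 5 ⇒ 4.** The aryl–vinyl bond of 9 is cut (Heck coupling) to iodide 8 and styrene 5. The olefination alternatives need strong base, which aryl esters would not tolerate. Iodide 8 comes from commercial ketone 6 by iodination (7) and acylation. Styrene 5 comes from aldehyde 4 by methylenation.

**3 ⇒ 2 ⇒ 1.** The hydroxymethyl group of 3 is the reduced formyl group of 2, which comes from trihydroxybenzaldehyde 1 by dibenzylation. The chelated ortho hydroxyl that survives becomes O1 of the upper unit.

## Roads not taken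

Alternative 1: Aryne annulation. The cut is O1–C8a and C4–C4a of the upper ring C. The forward key step treats methyl (2S,3R)-3-[3,4-bis(benzyloxy)phenyl]-3-hydroxy-2-[2,4,6-tris(methoxymethoxy)phenyl]propanoate A2 and 3,5-bis(benzyloxy)-2-(trimethylsilyl)phenyl trifluoromethanesulfonate A3 with CsF. The alkoxide of A2 adds to the aryne released from A3, and the resulting aryl anion acylates on the ester of A2 to give (2R,3S)-5,7-bis(benzyloxy)-2-[3,4-bis(benzyloxy)phenyl]-3-[2,4,6-tris(methoxymethoxy)phenyl]chroman-4-one A1.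
- Merits: C4 arrives as the ketone in A1, so no C–H oxidation is needed, and the alkoxy group next to the aryne from A3 directs the oxygen to the correct carbon. In the first of these respects this road is better than the chosen one.
- Weak points: the alkoxide of A2 is a β-alkoxy ester with an α-aryl group, so retro-aldol cleavage and C3 epimerisation are expected under fluoride. A hindered secondary alkoxide must also capture the aryne, and the aryl anion must acylate before it is protonated. The stereocentres of A2 are made before the ring in an anti-selective aryl-acetate aldol that is itself not routine. A1 is a base-labile 3-arylflavanone that would then have to survive the whole lower-unit construction.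
- Comparison: the chosen plan pays with a late C4 oxidation. In return it forms both stereocentres in the ring-closing step under acid catalysis only, and keeps the upper unit as a robust flavan until the end.

Alternative 2: Cyclobutenone–alkyne benzannulation. The cut is C8''–C8a'' and C6''–C7'' of the lower ring A. Heating (2R,3S)-5,7-bis(benzyloxy)-2-[3,4-bis(benzyloxy)phenyl]-3-[(triisopropylsilyloxy)ethynyl]chroman A5 with 3-(benzyloxy)cyclobut-2-en-1-one A6 would grow the lower ring A on C3 and give 5-(benzyloxy)-2-{(2R,3S)-5,7-bis(benzyloxy)-2-[3,4-bis(benzyloxy)phenyl]chroman-3-yl}-3-(triisopropylsilyloxy)phenol A4. In this benzannulation A6 supplies C4a'', C5'', C6'' and C8a'', and the alkyne of A5 supplies C7'' and C8''.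
- Merits: the three oxygens of the lower ring in A4 are formed already differentiated, with the free hydroxyl next to the inter-unit bond. The 8''-regiochemistry is thus fixed by construction, which is better than the selective dibenzylation the chosen plan relies on. The four-carbon partner A6 is small and achiral.
- Weak points: the strategy does nothing for C2 and C3. A5 must first be made as a single trans enantiomer, which is the hard part of the problem. The siloxyalkyne of A5 sits on a branched carbon and must survive the thermal cascade with A6. A4 still needs acylation at C4a'' in the presence of the equally electron-rich upper ring A, the lower ring C, and the same C4 oxidation as the chosen plan.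
- Comparison: the chosen plan sets against the born-differentiated ring a shorter sequence and a key step that creates the stereocentres rather than inheriting them.

Alternative 3: Carbene C–H insertion. The cut is C2–C3. A chiral dirhodium tetracarboxylate such as Rh2(S-PTTL)4 would convert 2-diazo-1-{4-(benzyloxy)-2,6-bis[3,4-bis(benzyloxy)benzyloxy]phenyl}-2-[2,4,6-tris(tert-butyldimethylsilyloxy)phenyl]ethan-1-one A8 into a carbene that inserts into a benzylic C–H of one ortho ether. The product would be (2R,3S)-7-(benzyloxy)-5-[3,4-bis(benzyloxy)benzyloxy]-2-[3,4-bis(benzyloxy)phenyl]-3-[2,4,6-tris(tert-butyldimethylsilyloxy)phenyl]chroman-4-one A7.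
- Merits: the ketone is in place in A7, the carbon skeleton of A8 is assembled convergently, and both stereocentres arise in the ring-closing step. On the first point it is better than the chosen plan; on the last it is equal.
- Weak points: in A8 the ether oxygen lies between the carbene carbon and the C–H bond. Attack of the carbene on that oxygen followed by a 1,2-shift would contract the ring to a five-membered one, and this is the expected competitor of six-membered insertion. The carbene carbon carries an aryl group with two ortho silyloxy groups and is very crowded, as is the diazo transfer that makes A8. One 3,4-bis(benzyloxy)benzyl group is carried as waste, and A7 is again a base-labile 3-arylflavanone at an early stage.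
- Comparison: the chosen plan sets against the free ketone a ring-closure mode with no competing ylide channel and two simple, separately made partners.

Key step: step 7

Remark on the chemistry: the sense of induction of the phosphoric acid in step 7 and of the bisphosphine in step 11 cannot be derived with certainty for these substrates, so the antipodes written are the expected ones and would be exchanged if a model run shows the opposite sense; "chroman" means 3,4-dihydro-2H-chromene, and doubly primed locants refer to the lower unit.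

## Route

Step 1
Reactants: 1 2,4,6-trihydroxybenzaldehyde
Product: 2 2,4-bis(benzyloxy)-6-hydroxybenzaldehyde
Conditions: BnBr (2.05 equiv), K2CO3, DMF, 0 °C to rt
Reagents that add atoms: benzyl bromide, BrCc1ccccc1
Why: Williamson etherification under weak base; the para hydroxyl and one ortho hydroxyl are alkylated, after which the remaining ortho hydroxyl is locked in a hydrogen bond to the formyl group and is the least nucleophilic, so the reaction should stop at the diether.

Step 2
Reactants: 2 2,4-bis(benzyloxy)-6-hydroxybenzaldehyde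
Product: 3 3,5-bis(benzyloxy)-2-(hydroxymethyl)phenol
Conditions: NaBH4, THF/MeOH, 0 °C; aqueous NH4Cl quench at pH 7
Reagents that add atoms: none
Why: Borohydride reduction of a salicylaldehyde; low temperature and a neutral quench are specified because this electron-rich salicyl alcohol ionises easily (the reactivity used in step 7) and would otherwise be reduced further or oligomerise.

Step 3
Reactants: 4 3,4-bis(benzyloxy)benzaldehyde
Product: 5 1,2-bis(benzyloxy)-4-ethenylbenzene
Conditions: Ph3PCH3Br, KOtBu, THF, 0 °C to rt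
Reagents that add atoms: methyltriphenylphosphonium bromide, [Br-].C[P+](c1ccccc1)(c1ccccc1)c1ccccc1
Why: Wittig methylenation with the non-stabilised ylide; no stereochemical issue arises and benzyl ethers are inert.

Step 4
Reactants: 6 1-(2,4,6-trihydroxyphenyl)ethan-1-one
Product: 7 1-(2,4,6-trihydroxy-3-iodophenyl)ethan-1-one
Conditions: N-iodosuccinimide (1.0 equiv), MeCN, 0 °C, dark
Reagents that add atoms: N-iodosuccinimide, O=C1CCC(=O)N1I
Why: Electrophilic aromatic iodination of an acylphloroglucinol; the two free ring positions are equivalent, and one equivalent of reagent at low temperature should stop at the mono-iodide because the first iodine deactivates and crowds the ring.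

Step 5
Reactants: 7 1-(2,4,6-trihydroxy-3-iodophenyl)ethan-1-one
Product: 8 2-acetyl-4-iodobenzene-1,3,5-triyl tris(2,2-dimethylpropanoate)
Conditions: PivCl (4.5 equiv), Et3N, DMAP (cat.), CH2Cl2, 0 °C to reflux
Reagents that add atoms: pivaloyl chloride, CC(C)(C)C(Cl)=O
Why: DMAP-catalysed acylation of phenols; all three oxygens become hindered esters, so this ring is a poor cation-stabilising group in step 7 and can later be unmasked without touching benzyl ethers.

Step 6
Reactants: 8 2-acetyl-4-iodobenzene-1,3,5-triyl tris(2,2-dimethylpropanoate); 5 1,2-bis(benzyloxy)-4-ethenylbenzene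
Product: 9 2-acetyl-4-{(E)-2-[3,4-bis(benzyloxy)phenyl]ethenyl}benzene-1,3,5-triyl tris(2,2-dimethylpropanoate)
Conditions: Pd(OAc)2 (5 mol %), P(t-Bu)3·HBF4 (10 mol %), Cy2NMe, 1,4-dioxane, 80 °C
Reagents that add atoms: none
Why: Mizoroki–Heck reaction: oxidative addition of the aryl iodide to zerovalent palladium, syn insertion of the styrene at its terminal carbon and syn β-hydride elimination give the E alkene; the bulky electron-rich phosphine is chosen for the di-ortho-substituted iodide, and a hindered amine in dry dioxane spares the aryl pivalates.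

Step 7
Reactants: 3 3,5-bis(benzyloxy)-2-(hydroxymethyl)phenol; 9 2-acetyl-4-{(E)-2-[3,4-bis(benzyloxy)phenyl]ethenyl}benzene-1,3,5-triyl tris(2,2-dimethylpropanoate)
Product: 11 2-acetyl-4-{(2R,3S)-5,7-bis(benzyloxy)-2-[3,4-bis(benzyloxy)phenyl]chroman-3-yl}benzene-1,3,5-triyl tris(2,2-dimethylpropanoate), via o-quinone methide 10 (not isolated)
Conditions: (R)-3,3'-bis(2,4,6-triisopropylphenyl)-1,1'-binaphthyl-2,2'-diyl hydrogen phosphate (10 mol %), 5 Å MS, toluene, 0 °C to rt, 3 (1.5 equiv) added over 8 h
Reagents that add atoms: none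
Why: The phosphoric acid ionises the benzylic alcohol of 3, and loss of water gives o-quinone methide 10, which stays hydrogen-bonded to the chiral phosphate; the benzyloxy groups ortho and para to the methide carbon make this species accessible from a primary alcohol. The stilbene carbon remote from the 3,4-bis(benzyloxy)phenyl ring adds to the exocyclic methylene (C3–C4) while the quinone oxygen closes onto the developing benzylic cation (O1–C2), an asynchronous concerted inverse-electron-demand oxa-[4+2] cycloaddition. The closest known reaction type is the chiral phosphoric acid-catalysed [4+2] cycloaddition of in situ generated o-quinone methides with electron-rich styrenes, which gives 2-arylchromans. Ring C is closed in the cycloaddition mode, its C–C and C–O bonds being formed across the same face of the alkene. The trans relation of C2 and C3 follows from suprafacial addition to the E alkene and is also the diequatorial arrangement that a stepwise closure would prefer; their absolute configuration is set by the catalyst, whose 3,3'-aryl groups shield one face of the bound quinone methide as the alkene approaches. Regioselectivity is required and is secured by the substrate: the cation is stabilised by the para benzyloxy group of the coplanar catechol ring, whereas the other aryl ring is twisted by two ortho substituents and carries three acyloxy groups and an acetyl group. Chemoselectivity against self-condensation of 10 with the nucleophilic ring of 3 is served by slow addition of 3 to the solution of 9 and catalyst.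

Step 8
Reactants: 11 2-acetyl-4-{(2R,3S)-5,7-bis(benzyloxy)-2-[3,4-bis(benzyloxy)phenyl]chroman-3-yl}benzene-1,3,5-triyl tris(2,2-dimethylpropanoate)
Product: 12 1-{3-[(2R,3S)-5,7-bis(benzyloxy)-2-[3,4-bis(benzyloxy)phenyl]chroman-3-yl]-2,4,6-trihydroxyphenyl}ethan-1-one
Conditions: NaOMe (6 equiv), MeOH/THF, argon, 0 to 40 °C; then 1 M HCl to pH 4
Reagents that add atoms: none
Why: Methanolysis (transesterification) of aryl pivalates, driven by the good acylphloroglucinol leaving group; at the flavan oxidation level the upper unit has no base-labile site, and exclusion of air protects the triphenoxide.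

Step 9
Reactants: 12 1-{3-[(2R,3S)-5,7-bis(benzyloxy)-2-[3,4-bis(benzyloxy)phenyl]chroman-3-yl]-2,4,6-trihydroxyphenyl}ethan-1-one
Product: 13 1-{4,6-bis(benzyloxy)-3-[(2R,3S)-5,7-bis(benzyloxy)-2-[3,4-bis(benzyloxy)phenyl]chroman-3-yl]-2-hydroxyphenyl}ethan-1-one
Conditions: BnBr (2.05 equiv), K2CO3, DMF, argon, 0 °C to rt
Reagents that add atoms: benzyl bromide, BrCc1ccccc1
Why: Regioselective Williamson etherification: the hydroxyl para to the acetyl group (most acidic) and the less hindered of the two ortho hydroxyls react, leaving the hydroxyl wedged between the acetyl group and the chromanyl carbon and held in the stronger hydrogen bond to the ketone; this is the oxygen that must become O1''.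

Step 10
Reactants: 13 1-{4,6-bis(benzyloxy)-3-[(2R,3S)-5,7-bis(benzyloxy)-2-[3,4-bis(benzyloxy)phenyl]chroman-3-yl]-2-hydroxyphenyl}ethan-1-one
Product: 15 5,7-bis(benzyloxy)-8-{(2R,3S)-5,7-bis(benzyloxy)-2-[3,4-bis(benzyloxy)phenyl]chroman-3-yl}-4H-chromen-4-one, via enaminone 14 (not isolated)
Conditions: Me2NCH(OMe)2, toluene, 90 °C; then conc. HCl (1.2 equiv), CH2Cl2, rt
Reagents that add atoms: N,N-dimethylformamide dimethyl acetal, COC(OC)N(C)C
Why: Enaminone route to chromones: condensation of the methyl ketone with the formamide acetal gives the vinylogous amide 14, and acid-promoted conjugate addition of the only free phenol with loss of dimethylamine closes the pyranone (6-endo addition–elimination), so the 8''-linked chromone is the only ring isomer that can form.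

Step 11
Reactants: 15 5,7-bis(benzyloxy)-8-{(2R,3S)-5,7-bis(benzyloxy)-2-[3,4-bis(benzyloxy)phenyl]chroman-3-yl}-4H-chromen-4-one; 16 [4-(benzyloxy)phenyl]boronic acid
Product: 17 (2R)-5,7-bis(benzyloxy)-2-[4-(benzyloxy)phenyl]-8-{(2R,3S)-5,7-bis(benzyloxy)-2-[3,4-bis(benzyloxy)phenyl]chroman-3-yl}chroman-4-one
Conditions: [Rh(OH)(cod)]2 (2.5 mol %), (R)-2,2'-bis[bis(3,4,5-trifluorophenyl)phosphino]-6,6'-dimethoxy-1,1'-biphenyl (5.5 mol %), 16 (3 equiv), toluene/H2O, 30 °C
Reagents that add atoms: none
Why: Rhodium-catalysed asymmetric 1,4-addition of an arylboronic acid to a chromone (Hayashi–Miyaura reaction): transmetalation gives an aryl complex of monovalent rhodium, the C2''=C3'' bond inserts on the face selected by the ligand, and hydrolysis of the oxa-π-allyl releases the flavanone; C2'' is set by catalyst control, and the base-free medium suppresses retro-oxa-Michael opening of the product.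

Step 12
Reactants: 17 (2R)-5,7-bis(benzyloxy)-2-[4-(benzyloxy)phenyl]-8-{(2R,3S)-5,7-bis(benzyloxy)-2-[3,4-bis(benzyloxy)phenyl]chroman-3-yl}chroman-4-one
Product: 18 (2R)-5,7-bis(benzyloxy)-2-[4-(benzyloxy)phenyl]-8-{(2R,3R)-5,7-bis(benzyloxy)-2-[3,4-bis(benzyloxy)phenyl]-4-hydroxychroman-3-yl}chroman-4-one (C4 epimers; C2 and C3 unchanged in space)
Conditions: DDQ (1.3 equiv), CH2Cl2/H2O (18:1), 0 °C to rt
Reagents that add atoms: water, O
Why: Benzylic oxidation by hydride abstraction: C4 is the only C–H that is ortho and para to two ether oxygens of ring A, as in the C4 activation of benzylated flavan-3-ols, and water captures the cation, expected trans to the C3 aryl group; the carbonyl-deactivated lower flavanone should not react at this temperature, and the C4 configuration is irrelevant because it is oxidised next.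

Step 13
Reactants: 18 (2R)-5,7-bis(benzyloxy)-2-[4-(benzyloxy)phenyl]-8-{(2R,3R)-5,7-bis(benzyloxy)-2-[3,4-bis(benzyloxy)phenyl]-4-hydroxychroman-3-yl}chroman-4-one
Product: 19 (2R,3S)-5,7-bis(benzyloxy)-2-[3,4-bis(benzyloxy)phenyl]-3-{(2R)-5,7-bis(benzyloxy)-2-[4-(benzyloxy)phenyl]-4-oxochroman-8-yl}chroman-4-one
Conditions: Dess–Martin periodinane, NaHCO3, CH2Cl2, 0 °C to rt
Reagents that add atoms: none
Why: Dess–Martin oxidation of a secondary benzylic alcohol under buffered, non-basic conditions, so that C3 (now α to the ketone) and both ring C systems never meet base.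

Step 14
Reactants: 19 (2R,3S)-5,7-bis(benzyloxy)-2-[3,4-bis(benzyloxy)phenyl]-3-{(2R)-5,7-bis(benzyloxy)-2-[4-(benzyloxy)phenyl]-4-oxochroman-8-yl}chroman-4-one
Product: 20 (2R,3S)-2-(3,4-dihydroxyphenyl)-5,7-dihydroxy-3-[(2R)-5,7-dihydroxy-2-(4-hydroxyphenyl)-4-oxochroman-8-yl]chroman-4-one
Conditions: H2 (1 atm), Pd(OH)2/C, THF/MeOH, rt
Reagents that add atoms: none
Why: Hydrogenolysis of seven aryl benzyl ethers over palladium under neutral conditions; neither flavanone is exposed to acid or base, and the run is stopped at the end of hydrogen uptake to avoid cleavage of the benzylic C2–O bonds.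

## Compound list

1 | 2,4,6-trihydroxybenzaldehyde | O=Cc1c(O)cc(O)cc1O | starting material
2 | 2,4-bis(benzyloxy)-6-hydroxybenzaldehyde | O=Cc1c(O)cc(OCc2ccccc2)cc1OCc1ccccc1 | intermediate
3 | 3,5-bis(benzyloxy)-2-(hydroxymethyl)phenol | OCc1c(O)cc(OCc2ccccc2)cc1OCc1ccccc1 | intermediate
4 | 3,4-bis(benzyloxy)benzaldehyde | O=Cc1ccc(OCc2ccccc2)c(OCc2ccccc2)c1 | starting material
5 | 1,2-bis(benzyloxy)-4-ethenylbenzene | C=Cc1ccc(OCc2ccccc2)c(OCc2ccccc2)c1 | intermediate
6 | 1-(2,4,6-trihydroxyphenyl)ethan-1-one | CC(=O)c1c(O)cc(O)cc1O | starting material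
7 | 1-(2,4,6-trihydroxy-3-iodophenyl)ethan-1-one | CC(=O)c1c(O)cc(O)c(I)c1O | intermediate
8 | 2-acetyl-4-iodobenzene-1,3,5-triyl tris(2,2-dimethylpropanoate) | CC(=O)c1c(OC(=O)C(C)(C)C)cc(OC(=O)C(C)(C)C)c(I)c1OC(=O)C(C)(C)C | intermediate
9 | 2-acetyl-4-{(E)-2-[3,4-bis(benzyloxy)phenyl]ethenyl}benzene-1,3,5-triyl tris(2,2-dimethylpropanoate) | CC(=O)c1c(OC(=O)C(C)(C)C)cc(OC(=O)C(C)(C)C)c(/C=C/c2ccc(OCc3ccccc3)c(OCc3ccccc3)c2)c1OC(=O)C(C)(C)C | intermediate
10 | 3,5-bis(benzyloxy)-6-methylidenecyclohexa-2,4-dien-1-one (o-quinone methide, not isolated) | C=C1C(=O)C=C(OCc2ccccc2)C=C1OCc1ccccc1 | intermediate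
11 | 2-acetyl-4-{(2R,3S)-5,7-bis(benzyloxy)-2-[3,4-bis(benzyloxy)phenyl]chroman-3-yl}benzene-1,3,5-triyl tris(2,2-dimethylpropanoate) | CC(=O)c1c(OC(=O)C(C)(C)C)cc(OC(=O)C(C)(C)C)c([C@@H]2Cc3c(OCc4ccccc4)cc(OCc4ccccc4)cc3O[C@H]2c2ccc(OCc3ccccc3)c(OCc3ccccc3)c2)c1OC(=O)C(C)(C)C | intermediate
12 | 1-{3-[(2R,3S)-5,7-bis(benzyloxy)-2-[3,4-bis(benzyloxy)phenyl]chroman-3-yl]-2,4,6-trihydroxyphenyl}ethan-1-one | CC(=O)c1c(O)cc(O)c([C@@H]2Cc3c(OCc4ccccc4)cc(OCc4ccccc4)cc3O[C@H]2c2ccc(OCc3ccccc3)c(OCc3ccccc3)c2)c1O | intermediate
13 | 1-{4,6-bis(benzyloxy)-3-[(2R,3S)-5,7-bis(benzyloxy)-2-[3,4-bis(benzyloxy)phenyl]chroman-3-yl]-2-hydroxyphenyl}ethan-1-one | CC(=O)c1c(OCc2ccccc2)cc(OCc2ccccc2)c([C@@H]2Cc3c(OCc4ccccc4)cc(OCc4ccccc4)cc3O[C@H]2c2ccc(OCc3ccccc3)c(OCc3ccccc3)c2)c1O | intermediate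
14 | (E)-1-{4,6-bis(benzyloxy)-3-[(2R,3S)-5,7-bis(benzyloxy)-2-[3,4-bis(benzyloxy)phenyl]chroman-3-yl]-2-hydroxyphenyl}-3-(dimethylamino)prop-2-en-1-one (enaminone, not isolated) | CN(C)/C=C/C(=O)c1c(OCc2ccccc2)cc(OCc2ccccc2)c([C@@H]2Cc3c(OCc4ccccc4)cc(OCc4ccccc4)cc3O[C@H]2c2ccc(OCc3ccccc3)c(OCc3ccccc3)c2)c1O | intermediate
15 | 5,7-bis(benzyloxy)-8-{(2R,3S)-5,7-bis(benzyloxy)-2-[3,4-bis(benzyloxy)phenyl]chroman-3-yl}-4H-chromen-4-one | O=C1C=COc2c1c(OCc1ccccc1)cc(OCc1ccccc1)c2[C@@H]1Cc2c(OCc3ccccc3)cc(OCc3ccccc3)cc2O[C@H]1c1ccc(OCc2ccccc2)c(OCc2ccccc2)c1 | intermediate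
16 | [4-(benzyloxy)phenyl]boronic acid | OB(O)c1ccc(OCc2ccccc2)cc1 | starting material
17 | (2R)-5,7-bis(benzyloxy)-2-[4-(benzyloxy)phenyl]-8-{(2R,3S)-5,7-bis(benzyloxy)-2-[3,4-bis(benzyloxy)phenyl]chroman-3-yl}chroman-4-one | O=C1C[C@H](c2ccc(OCc3ccccc3)cc2)Oc2c1c(OCc1ccccc1)cc(OCc1ccccc1)c2[C@@H]1Cc2c(OCc3ccccc3)cc(OCc3ccccc3)cc2O[C@H]1c1ccc(OCc2ccccc2)c(OCc2ccccc2)c1 | intermediate
18 | (2R)-5,7-bis(benzyloxy)-2-[4-(benzyloxy)phenyl]-8-{(2R,3R)-5,7-bis(benzyloxy)-2-[3,4-bis(benzyloxy)phenyl]-4-hydroxychroman-3-yl}chroman-4-one (C4 epimers, C4 left undefined) | O=C1C[C@H](c2ccc(OCc3ccccc3)cc2)Oc2c1c(OCc1ccccc1)cc(OCc1ccccc1)c2[C@@H]1C(O)c2c(OCc3ccccc3)cc(OCc3ccccc3)cc2O[C@H]1c1ccc(OCc2ccccc2)c(OCc2ccccc2)c1 | intermediate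
19 | (2R,3S)-5,7-bis(benzyloxy)-2-[3,4-bis(benzyloxy)phenyl]-3-{(2R)-5,7-bis(benzyloxy)-2-[4-(benzyloxy)phenyl]-4-oxochroman-8-yl}chroman-4-one | O=C1C[C@H](c2ccc(OCc3ccccc3)cc2)Oc2c1c(OCc1ccccc1)cc(OCc1ccccc1)c2[C@@H]1C(=O)c2c(OCc3ccccc3)cc(OCc3ccccc3)cc2O[C@H]1c1ccc(OCc2ccccc2)c(OCc2ccccc2)c1 | intermediate
20 | (2R,3S)-2-(3,4-dihydroxyphenyl)-5,7-dihydroxy-3-[(2R)-5,7-dihydroxy-2-(4-hydroxyphenyl)-4-oxochroman-8-yl]chroman-4-one | O=C1C[C@H](c2ccc(O)cc2)Oc2c1c(O)cc(O)c2[C@@H]1C(=O)c2c(O)cc(O)cc2O[C@H]1c1ccc(O)c(O)c1 | target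

## Step count and least certain steps

Total: 14 steps. Longest linear sequence: 11 steps (6 → 7 → 8 → 9 → 11 → 12 → 13 → 15 → 17 → 18 → 19 → 20).

**Step 7 (key step).**
- Risk: self-condensation of the quinone methide with the nucleophilic ring of its own precursor may outrun addition to a hindered, only moderately electron-rich alkene. Facial discrimination may also be poor, because the stilbene offers the phosphate no hydrogen-bond donor and the new stereocentres lie on the alkene, not on the catalyst-bound partner.
- Fallback: from 3 and 9 the cycloaddition is run without asymmetric induction (diphenyl hydrogen phosphate, or heating in toluene). This gives the racemic trans adduct, that is 11 together with its enantiomer, 2-acetyl-4-{(2S,3R)-5,7-bis(benzyloxy)-2-[3,4-bis(benzyloxy)phenyl]chroman-3-yl}benzene-1,3,5-triyl tris(2,2-dimethylpropanoate) F1. The pair is separated by preparative chromatography on a chiral stationary phase, and the route is rejoined at 11.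

**Step 12.**
- Risk: the C4 cation may lose the C3 proton instead of taking up water, leading to a chromene that the oxidant would consume. Hydride transfer may be slow beside a C3 substituent that now carries a whole flavanone. The lower unit offers a second hydride donor at C2''.
- Fallback: the oxidation is moved one stage earlier, to the flat and less crowded chromone 15, which has no C2'' hydrogen, and is run in homogeneous wet dioxane to favour capture. This gives 5,7-bis(benzyloxy)-8-{(2R,3R)-5,7-bis(benzyloxy)-2-[3,4-bis(benzyloxy)phenyl]-4-hydroxychroman-3-yl}-4H-chromen-4-one F2. Dess–Martin oxidation then gives (2R,3S)-5,7-bis(benzyloxy)-2-[3,4-bis(benzyloxy)phenyl]-3-[5,7-bis(benzyloxy)-4-oxo-4H-chromen-8-yl]chroman-4-one F3. The base-free rhodium-catalysed arylation of step 11 is applied to F3 with 16, and the route is rejoined at 19.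

**Step 9.**
- Risk: alkylation may not discriminate well enough between the two hydroxyls ortho to the acetyl group, or may run on to the triether.
- Fallback: 12 is benzylated exhaustively (excess BnBr, K2CO3, DMF, 60 °C) to 1-{2,4,6-tris(benzyloxy)-3-[(2R,3S)-5,7-bis(benzyloxy)-2-[3,4-bis(benzyloxy)phenyl]chroman-3-yl]phenyl}ethan-1-one F4. One benzyl group is then removed with BCl3 (1 equiv, CH2Cl2, −78 °C). Chelation to the ketone limits cleavage to the ortho ethers, and the doubly flanked, twisted ether should go first with relief of strain, which returns the route to 13.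

**Step 11.**
- Risk: insertion into a chromone carrying a 5-alkoxy group and a bulky 8-substituent may be slow, so protodeboronation wins. The chiral upper unit may oppose the ligand (mismatched facial bias), or the product may open under the aqueous conditions.
- Fallback: from 13, Claisen–Schmidt condensation with 4-(benzyloxy)benzaldehyde (KOH, EtOH/THF; the upper unit is still a base-stable flavan) gives (E)-1-{4,6-bis(benzyloxy)-3-[(2R,3S)-5,7-bis(benzyloxy)-2-[3,4-bis(benzyloxy)phenyl]chroman-3-yl]-2-hydroxyphenyl}-3-[4-(benzyloxy)phenyl]prop-2-en-1-one F5. Oxa-Michael closure (NaOAc, EtOH, reflux) gives 17 together with its C2'' epimer, (2S)-5,7-bis(benzyloxy)-2-[4-(benzyloxy)phenyl]-8-{(2R,3S)-5,7-bis(benzyloxy)-2-[3,4-bis(benzyloxy)phenyl]chroman-3-yl}chroman-4-one F6. The two are diastereomers, separable on silica; F6 is reopened to F5 with base and recycled, and the route is rejoined at 17.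

**Step 6.**
- Risk: migratory insertion at an aryl–palladium centre flanked by two acyloxy groups may be slow, so reductive loss of iodine or attack at the internal alkene carbon competes.
- Fallback: from 5, cross-metathesis with 4,4,5,5-tetramethyl-2-vinyl-1,3,2-dioxaborolane (second-generation Grubbs catalyst, RuCl2(=CHPh)(H2IMes)(PCy3), CH2Cl2, 40 °C) gives 2-{(E)-2-[3,4-bis(benzyloxy)phenyl]ethenyl}-4,4,5,5-tetramethyl-1,3,2-dioxaborolane F7. Suzuki–Miyaura coupling of F7 with 8 (Pd(OAc)2, 2-dicyclohexylphosphino-2',6'-dimethoxybiphenyl, K3PO4, toluene with a little water, 60 °C) replaces insertion by transmetalation and returns the route to 9.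

## Further compounds

F1 | step 7 | 2-acetyl-4-{(2S,3R)-5,7-bis(benzyloxy)-2-[3,4-bis(benzyloxy)phenyl]chroman-3-yl}benzene-1,3,5-triyl tris(2,2-dimethylpropanoate) | CC(=O)c1c(OC(=O)C(C)(C)C)cc(OC(=O)C(C)(C)C)c([C@H]2Cc3c(OCc4ccccc4)cc(OCc4ccccc4)cc3O[C@@H]2c2ccc(OCc3ccccc3)c(OCc3ccccc3)c2)c1OC(=O)C(C)(C)C
F2 | step 12 | 5,7-bis(benzyloxy)-8-{(2R,3R)-5,7-bis(benzyloxy)-2-[3,4-bis(benzyloxy)phenyl]-4-hydroxychroman-3-yl}-4H-chromen-4-one (C4 epimers, C4 left undefined) | O=C1C=COc2c1c(OCc1ccccc1)cc(OCc1ccccc1)c2[C@@H]1C(O)c2c(OCc3ccccc3)cc(OCc3ccccc3)cc2O[C@H]1c1ccc(OCc2ccccc2)c(OCc2ccccc2)c1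
F3 | step 12 | (2R,3S)-5,7-bis(benzyloxy)-2-[3,4-bis(benzyloxy)phenyl]-3-[5,7-bis(benzyloxy)-4-oxo-4H-chromen-8-yl]chroman-4-one | O=C1C=COc2c1c(OCc1ccccc1)cc(OCc1ccccc1)c2[C@@H]1C(=O)c2c(OCc3ccccc3)cc(OCc3ccccc3)cc2O[C@H]1c1ccc(OCc2ccccc2)c(OCc2ccccc2)c1
F4 | step 9 | 1-{2,4,6-tris(benzyloxy)-3-[(2R,3S)-5,7-bis(benzyloxy)-2-[3,4-bis(benzyloxy)phenyl]chroman-3-yl]phenyl}ethan-1-one | CC(=O)c1c(OCc2ccccc2)cc(OCc2ccccc2)c([C@@H]2Cc3c(OCc4ccccc4)cc(OCc4ccccc4)cc3O[C@H]2c2ccc(OCc3ccccc3)c(OCc3ccccc3)c2)c1OCc1ccccc1
F5 | step 11 | (E)-1-{4,6-bis(benzyloxy)-3-[(2R,3S)-5,7-bis(benzyloxy)-2-[3,4-bis(benzyloxy)phenyl]chroman-3-yl]-2-hydroxyphenyl}-3-[4-(benzyloxy)phenyl]prop-2-en-1-one | O=C(/C=C/c1ccc(OCc2ccccc2)cc1)c1c(OCc2ccccc2)cc(OCc2ccccc2)c([C@@H]2Cc3c(OCc4ccccc4)cc(OCc4ccccc4)cc3O[C@H]2c2ccc(OCc3ccccc3)c(OCc3ccccc3)c2)c1O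
F6 | step 11 | (2S)-5,7-bis(benzyloxy)-2-[4-(benzyloxy)phenyl]-8-{(2R,3S)-5,7-bis(benzyloxy)-2-[3,4-bis(benzyloxy)phenyl]chroman-3-yl}chroman-4-one | O=C1C[C@@H](c2ccc(OCc3ccccc3)cc2)Oc2c1c(OCc1ccccc1)cc(OCc1ccccc1)c2[C@@H]1Cc2c(OCc3ccccc3)cc(OCc3ccccc3)cc2O[C@H]1c1ccc(OCc2ccccc2)c(OCc2ccccc2)c1
F7 | step 6 | 2-{(E)-2-[3,4-bis(benzyloxy)phenyl]ethenyl}-4,4,5,5-tetramethyl-1,3,2-dioxaborolane | CC1(C)OB(/C=C/c2ccc(OCc3ccccc3)c(OCc3ccccc3)c2)OC1(C)C
A1 | alternative 1 | (2R,3S)-5,7-bis(benzyloxy)-2-[3,4-bis(benzyloxy)phenyl]-3-[2,4,6-tris(methoxymethoxy)phenyl]chroman-4-one | COCOc1cc(OCOC)cc(OCOC)c1[C@@H]1C(=O)c2c(OCc3ccccc3)cc(OCc3ccccc3)cc2O[C@H]1c1ccc(OCc2ccccc2)c(OCc2ccccc2)c1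
A2 | alternative 1 | methyl (2S,3R)-3-[3,4-bis(benzyloxy)phenyl]-3-hydroxy-2-[2,4,6-tris(methoxymethoxy)phenyl]propanoate | COC(=O)[C@@H](c1c(OCOC)cc(OCOC)cc1OCOC)[C@@H](O)c1ccc(OCc2ccccc2)c(OCc2ccccc2)c1
A3 | alternative 1 | 3,5-bis(benzyloxy)-2-(trimethylsilyl)phenyl trifluoromethanesulfonate | C[Si](C)(C)c1c(OCc2ccccc2)cc(OCc2ccccc2)cc1OS(=O)(=O)C(F)(F)F
A4 | alternative 2 | 5-(benzyloxy)-2-{(2R,3S)-5,7-bis(benzyloxy)-2-[3,4-bis(benzyloxy)phenyl]chroman-3-yl}-3-(triisopropylsilyloxy)phenol | Oc1cc(OCc2ccccc2)cc(O[Si](C(C)C)(C(C)C)C(C)C)c1[C@@H]1Cc2c(OCc3ccccc3)cc(OCc3ccccc3)cc2O[C@H]1c1ccc(OCc2ccccc2)c(OCc2ccccc2)c1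
A5 | alternative 2 | (2R,3S)-5,7-bis(benzyloxy)-2-[3,4-bis(benzyloxy)phenyl]-3-[(triisopropylsilyloxy)ethynyl]chroman | CC(C)[Si](OC#C[C@@H]1Cc2c(OCc3ccccc3)cc(OCc3ccccc3)cc2O[C@H]1c1ccc(OCc2ccccc2)c(OCc2ccccc2)c1)(C(C)C)C(C)C
A6 | alternative 2 | 3-(benzyloxy)cyclobut-2-en-1-one | O=C1C=C(OCc2ccccc2)C1
A7 | alternative 3 | (2R,3S)-7-(benzyloxy)-5-[3,4-bis(benzyloxy)benzyloxy]-2-[3,4-bis(benzyloxy)phenyl]-3-[2,4,6-tris(tert-butyldimethylsilyloxy)phenyl]chroman-4-one | CC(C)(C)[Si](C)(C)Oc1cc(O[Si](C)(C)C(C)(C)C)cc(O[Si](C)(C)C(C)(C)C)c1[C@@H]1C(=O)c2c(OCc3ccc(OCc4ccccc4)c(OCc4ccccc4)c3)cc(OCc3ccccc3)cc2O[C@H]1c1ccc(OCc2ccccc2)c(OCc2ccccc2)c1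
A8 | alternative 3 | 2-diazo-1-{4-(benzyloxy)-2,6-bis[3,4-bis(benzyloxy)benzyloxy]phenyl}-2-[2,4,6-tris(tert-butyldimethylsilyloxy)phenyl]ethan-1-one | [N-]=[N+]=C(C(=O)c1c(OCc2ccc(OCc3ccccc3)c(OCc3ccccc3)c2)cc(OCc2ccccc2)cc1OCc1ccc(OCc2ccccc2)c(OCc2ccccc2)c1)c1c(O[Si](C)(C)C(C)(C)C)cc(O[Si](C)(C)C(C)(C)C)cc1O[Si](C)(C)C(C)(C)C
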